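(The numbers were chosen freely; what happens was integrated by code.)

A small charge of electrophile sits stirred in the flask while nucleophile runs in at a steady rate, and I want to know how far the electrophile gets by the end of the feed.

the same everywhere: electrophile 0.050 M; time 15 s
- spring: nucleophile 2.50 equiv (fed, over 15 s)
- summer: nucleophile 5.00 equiv (fed, over 15 s)
- dusk: nucleophile 10.0 equiv (fed, over 15 s)

    electrophile + nucleophile → acid set free + target (k1 = 0.661 /M/s)
    nucleophile + acid set free ⇌ protonated nucleophile, settled at all times (K2 = 36900 /M)
    electrophile + target → side product (k3 = 1.58 /M/s)

- percent here means electrophile units held: one side product counts as two
- run time (spring): 15 s

- part of the electrophile that has reacted at the end, spring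
- part of the electrophile that has reacted at the end, summer
- part of the electrophile that has reacted at the end, dusk
- what raising the equivalents of nucleophile from its lowest to its highest value here does to the part of the electrophile that has reacted (changes below 5 percentage points count as none) (it falls / it rises / no change)

I take the capture of acid set free by nucleophile as settled, because at the full spring charge the ratio of protonated nucleophile to acid set free is 4610; it adds no time of its own, and its price is a second nucleophile per coupling. Two times remain. One is the time the coupling takes at the full charge, in spring 12.1 s. The other is what the feed really offers: [nucleophile] climbs in a straight line from zero, so its average over the run is reached with the weight of half the dosing time, 7.50 s, which is shorter than the first.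

Their ratio, 0.620 in spring, I call the exposure: the coupling constant times [nucleophile] as fed, summed over the run. It is the exponent of a pseudo-first-order decay with a rising rate constant, and it is 1.24 in summer and 2.48 in dusk. Coupling and capture both lower [nucleophile] while over-reaction with target eats electrophile; these pull opposite ways, so I drop them all and commit to one minus the exponential of minus the exposure: 46.2%, 71.1%, 91.6%.

The forecast gives 45.7%, 70.8%, 91.6%, and for the equivalents it rises, on the grounds that “more nucleophile clearly raises conversion”; in spring it stands 0.49 percentage points below mine.

The simulation gives 45.7%, 70.8%, 91.6%, and with more nucleophile it rises, by 46 points. With over-reaction struck out, summer reaches 62.6%, less than the full flask. The summer exposure of 1.24, which counts no over-reaction, gives 71.1%, and that stands 8.5 points above the struck flask.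

For the neighbour of dusk charged with 4.00 equiv, the exposure is 0.992, which gives 62.9%; that flask reaches 62.6%.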